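**Plan**

1. Labdane locants are used (C1–C10 decalin, C11–C16 side chain, C17 formyl carbon, C20 angular methyl). The retrosynthesis first cuts C12–C13 (B-alkyl Suzuki–Miyaura coupling with the (Z)-iodoenoate) and returns C17 to a silyloxymethyl group epimeric at C8.
2. The decalin is then cut at C5–C10 and C8–C9. These bonds lie 1,4 across ring B, so a diene C5=C6–C7=C8 and an enal C9=C10, joined by the ring A atoms C1–C4, map onto both rings of an open-chain trienal.
3. The trienal is cut at C6–C7 (alkenyl–alkenyl Suzuki–Miyaura coupling), C5=C6 (Takai olefination) and C3–C4 (Mukaiyama aldol), which leads back to geranyl acetate.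
4. Forward: the chain C11–C9–C10–C1–C3 comes from geranyl acetate, then C4/C5, C6 and C7/C8/C17 are added. Rings A and B close together in one cycloaddition, and C12 and C13–C16 are joined last.
5. Stereochemistry: C3 from a valine-derived oxazaborolidinone aldol; C5, C9 and C10 relayed from C3 and the alkene geometries in the cycloaddition; C8 by base equilibration of the C17 aldehyde; the 13Z alkene from the iodoenoate with retention.

Key step: step 11

Assumption: the oxazaborolidinone from N-tosyl-(S)-valine directs the silyl ketene acetal to the Si face of an unbranched aldehyde, which gives (3R)-6. If the sense were the reverse, the (R)-valine promoter would be used and nothing else would change.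

**Route**

Step 1
Reactants: 1 geranyl acetate
Product: 3 (2E)-3-methyl-6-oxohex-2-en-1-yl acetate, via secondary ozonide 2 (not isolated)
Conditions: O3 (1.0 equiv, Sudan Red 7B end point), CH2Cl2, −78 °C; then PPh3, −78 °C → rt
Reagents that add atoms: ozone, [O-][O+]=O
Why: Chemoselective ozonolysis with reductive work-up: electrophilic ozone should take the electron-rich C6=C7 alkene well before the C2=C3 alkene, which the allylic acetoxy group deactivates, and PPh3 reduces the ozonide to the aldehyde without touching the acetate.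

Step 2
Reactants: 3 (2E)-3-methyl-6-oxohex-2-en-1-yl acetate; 4 1-methoxy-2-methyl-1-(trimethylsilyloxy)prop-1-ene
Product: 6 methyl (3R,6E)-8-acetoxy-3-hydroxy-2,2,6-trimethyloct-6-enoate, via trimethylsilyl ether 5 (not isolated)
Conditions: N-tosyl-L-valine (1.1 equiv), BH3·THF (1.0 equiv), CH2Cl2, 0 °C → rt; then 3 and 4, −78 °C; 1 M HCl work-up
Reagents that add atoms: 4, 1-methoxy-2-methyl-1-(trimethylsilyloxy)prop-1-ene, COC(O[Si](C)(C)C)=C(C)C
Why: Kiyooka variant of the asymmetric Mukaiyama aldol reaction: the oxazaborolidinone made in the flask from N-tosyl-(S)-valine and borane binds the aldehyde and screens one face, so the silyl ketene acetal should add to the Si face and set C3 as R, while the nucleophile brings C4 with both methyl groups and C5 at the ester level; the acidic work-up frees the hydroxyl from its trimethylsilyl ether.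

Step 3
Reactants: 6 methyl (3R,6E)-8-acetoxy-3-hydroxy-2,2,6-trimethyloct-6-enoate
Product: 7 methyl (3R,6E)-3,8-dihydroxy-2,2,6-trimethyloct-6-enoate
Conditions: K2CO3 (0.2 equiv), MeOH, 0 °C
Reagents that add atoms: none
Why: Base-catalysed transesterification (methanolysis) removes the unhindered primary acetate, which could not survive the later hydride reduction, while the ester beside the quaternary carbon can only exchange methoxide for methoxide and the cold, catalytic conditions keep retro-aldol cleavage of the β-hydroxy ester at bay.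

Step 4
Reactants: 7 methyl (3R,6E)-3,8-dihydroxy-2,2,6-trimethyloct-6-enoate
Product: 8 methyl (3R,6E)-2,2,6-trimethyl-3,8-bis(triethylsilyloxy)oct-6-enoate
Conditions: Et3SiOTf (2.5 equiv), 2,6-lutidine, CH2Cl2, −78 → 0 °C
Reagents that add atoms: triethylsilyl trifluoromethanesulfonate, CC[Si](CC)(CC)OS(=O)(=O)C(F)(F)F
Why: Silyl triflate silylation with a hindered pyridine base is strong enough to cap the neopentyl-type secondary C3 hydroxyl along with the primary allylic one, and the triethylsilyl group is chosen so that the primary ether can later be removed in the presence of the other silyl ethers.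

Step 5
Reactants: 8 methyl (3R,6E)-2,2,6-trimethyl-3,8-bis(triethylsilyloxy)oct-6-enoate
Product: 9 (3R,6E)-2,2,6-trimethyl-3,8-bis(triethylsilyloxy)oct-6-en-1-ol
Conditions: i-Bu2AlH (2.5 equiv), CH2Cl2, −78 → 0 °C; aq. potassium sodium tartrate
Reagents that add atoms: none
Why: Diisobutylaluminium hydride reduction of the ester to the primary alcohol leaves silyl ethers and the isolated alkene untouched, and full reduction is taken on purpose because partial reduction of so hindered an ester is unreliable.

Step 6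
Reactants: 9 (3R,6E)-2,2,6-trimethyl-3,8-bis(triethylsilyloxy)oct-6-en-1-ol
Product: 10 (3R,6E)-2,2,6-trimethyl-3,8-bis(triethylsilyloxy)oct-6-enal
Conditions: Dess–Martin periodinane, NaHCO3, CH2Cl2, 0 °C → rt
Reagents that add atoms: none
Why: Dess–Martin oxidation under buffered conditions gives the aldehyde, which has no α-hydrogen and so cannot enolise or eliminate the β-silyloxy group; the Swern protocol is avoided because it can oxidise primary triethylsilyl ethers.

Step 7
Reactants: 10 (3R,6E)-2,2,6-trimethyl-3,8-bis(triethylsilyloxy)oct-6-enal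
Product: 11 (1E,4R,7E)-1-iodo-3,3,7-trimethyl-4,9-bis(triethylsilyloxy)nona-1,7-diene
Conditions: CrCl2 (6 equiv), CHI3 (2 equiv), THF/1,4-dioxane, 0 °C → rt
Reagents that add atoms: iodoform, IC(I)I
Why: Takai olefination: the geminal dichromium reagent formed from CHI3 and CrCl2 adds to the aldehyde and eliminates, which should give the (E)-alkenyl iodide with high selectivity for an α-quaternary aldehyde, and the neutral conditions spare both silyl ethers.

Step 8
Reactants: 11 (1E,4R,7E)-1-iodo-3,3,7-trimethyl-4,9-bis(triethylsilyloxy)nona-1,7-diene; 12 (E)-3-(tert-butyldimethylsilyloxy)prop-1-enylboronic acid pinacol ester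
Product: 13 (2E,6R,8E,10E)-12-(tert-butyldimethylsilyloxy)-3,7,7-trimethyl-1,6-bis(triethylsilyloxy)dodeca-2,8,10-triene
Conditions: PdCl2(dppf) (5 mol %), aq. K3PO4, THF, rt → 40 °C
Reagents that add atoms: 12, (E)-3-(tert-butyldimethylsilyloxy)prop-1-enylboronic acid pinacol ester, CC(C)(C)[Si](C)(C)OC/C=C/B1OC(C)(C)C(C)(C)O1
Why: Suzuki–Miyaura coupling of an alkenyl iodide with an alkenylboronate under zerovalent palladium catalysis proceeds with retention at both partners, so the C6–C7 bond is formed and the (E,E)-diene with its C17 silyloxymethyl terminus is delivered in one step without any hydride reagent.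

Step 9
Reactants: 13 (2E,6R,8E,10E)-12-(tert-butyldimethylsilyloxy)-3,7,7-trimethyl-1,6-bis(triethylsilyloxy)dodeca-2,8,10-triene
Product: 14 (2E,6R,8E,10E)-12-(tert-butyldimethylsilyloxy)-3,7,7-trimethyl-6-(triethylsilyloxy)dodeca-2,8,10-trien-1-ol
Conditions: PPTS (0.1 equiv), MeOH/CH2Cl2, −10 → 0 °C
Reagents that add atoms: none
Why: Acid-catalysed methanolysis of silyl ethers follows steric rank, so the primary allylic triethylsilyl ether should cleave much faster than the primary tert-butyldimethylsilyl ether and the secondary triethylsilyl ether shielded by the adjacent quaternary carbon.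

Step 10
Reactants: 14 (2E,6R,8E,10E)-12-(tert-butyldimethylsilyloxy)-3,7,7-trimethyl-6-(triethylsilyloxy)dodeca-2,8,10-trien-1-ol
Product: 15 (2E,6R,8E,10E)-12-(tert-butyldimethylsilyloxy)-3,7,7-trimethyl-6-(triethylsilyloxy)dodeca-2,8,10-trienal
Conditions: MnO2 (20 equiv), CH2Cl2, rt
Reagents that add atoms: none
Why: Allylic oxidation with activated MnO2 stops at the aldehyde, acts only on the allylic alcohol and should keep the (E) geometry of the geranial-type enal, which gives the cyclisation substrate.

Step 11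
Reactants: 15 (2E,6R,8E,10E)-12-(tert-butyldimethylsilyloxy)-3,7,7-trimethyl-6-(triethylsilyloxy)dodeca-2,8,10-trienal
Product: 16 (1R,2R,4aS,6R,8aR)-2-[(tert-butyldimethylsilyloxy)methyl]-5,5,8a-trimethyl-6-(triethylsilyloxy)-1,2,4a,5,6,7,8,8a-octahydronaphthalene-1-carbaldehyde (trans-fused; C9 formyl cis to the C10 methyl; C8 silyloxymethyl axial and cis to both)
Conditions: Me2AlCl (1.5 equiv), CH2Cl2, −78 → −20 °C
Reagents that add atoms: none
Why: Me2AlCl binds the formyl oxygen and lowers the LUMO of the enal, and a concerted but asynchronous [4+2] cycloaddition follows in which the C10–C5 bond runs ahead of the C9–C8 bond. The closest known reaction type is the Lewis-acid-promoted intramolecular Diels–Alder reaction of (E,E,E)-deca-1,7,9-trienals, which gives trans-fused octalins that carry an angular methyl group. Ring B closes as the six-membered cycloadduct ring (C5 to C10), and ring A closes in the same transition state as the fused, chair-like six-membered ring made of the tether and the two reacting termini (C10, C1, C2, C3, C4, C5). At C9 the (E)-enal geometry keeps the formyl group cis to the C10 methyl group; at C8 the (E,E)-diene geometry puts C17 cis to C4 across ring B, the axial epimer that is corrected in step 17; at C5 and C10 the endo position of the aluminium-bound formyl group holds the tether anti and gives the trans ring fusion. The absolute sense of all four centres is relayed from C3, whose silyloxy group takes the equatorial site of the chair-like tether and so leaves one diene face open. The step needs endo and diene-face selectivity: the first is secured by Lewis acid complexation of the (E)-enal, the second by the C3 substituent, and the gem-dimethyl group at C4 favours the folded reactive conformer.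

Step 12
Reactants: 16 (1R,2R,4aS,6R,8aR)-2-[(tert-butyldimethylsilyloxy)methyl]-5,5,8a-trimethyl-6-(triethylsilyloxy)-1,2,4a,5,6,7,8,8a-octahydronaphthalene-1-carbaldehyde
Product: 17 (1R,2R,4aS,6R,8aR)-2-[(tert-butyldimethylsilyloxy)methyl]-5,5,8a-trimethyl-6-(triethylsilyloxy)decahydronaphthalene-1-carbaldehyde
Conditions: H2 (1 atm), 10% Pd/C, EtOAc, rt
Reagents that add atoms: none
Why: Heterogeneous catalytic hydrogenation saturates the cis-disubstituted C6=C7 alkene, creates no stereocentre and should leave the hindered aldehyde and both silyl ethers intact in a non-protic solvent.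

Step 13
Reactants: 17 (1R,2R,4aS,6R,8aR)-2-[(tert-butyldimethylsilyloxy)methyl]-5,5,8a-trimethyl-6-(triethylsilyloxy)decahydronaphthalene-1-carbaldehyde
Product: 18 tert-butyl{[(1R,2R,4aS,6R,8aS)-1-ethenyl-5,5,8a-trimethyl-6-(triethylsilyloxy)decahydronaphthalen-2-yl]methoxy}dimethylsilane
Conditions: Ph3PCH3Br, KN(SiMe3)2, THF, 0 °C; then 17, −78 °C → rt
Reagents that add atoms: methyltriphenylphosphonium bromide, C[P+](c1ccccc1)(c1ccccc1)c1ccccc1.[Br-]
Why: Wittig methylenation with the unstabilised ylide converts the C11 aldehyde into the vinyl group; the formyl group already sits in the equatorial position at C9, so brief contact with the basic ylide should not change that centre.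

Step 14
Reactants: 18 tert-butyl{[(1R,2R,4aS,6R,8aS)-1-ethenyl-5,5,8a-trimethyl-6-(triethylsilyloxy)decahydronaphthalen-2-yl]methoxy}dimethylsilane; 19 methyl (2Z)-3-iodobut-2-enoate
Product: 21 methyl (2Z)-5-[(1R,2R,4aS,6R,8aS)-2-[(tert-butyldimethylsilyloxy)methyl]-5,5,8a-trimethyl-6-(triethylsilyloxy)decahydronaphthalen-1-yl]-3-methylpent-2-enoate, via B-alkyl-9-borabicyclononane 20 (not isolated)
Conditions: 9-BBN dimer, THF, rt → 50 °C; then 19, PdCl2(dppf) (5 mol %), AsPh3, aq. Cs2CO3, DMF, rt
Reagents that add atoms: 19, methyl (2Z)-3-iodobut-2-enoate, COC(=O)/C=C(/C)I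
Why: Anti-Markovnikov hydroboration of the monosubstituted alkene with 9-BBN followed by B-alkyl Suzuki–Miyaura coupling: the primary alkylborane transfers its alkyl group to palladium after base activation, and oxidative addition and reductive elimination keep the geometry of the (Z)-iodoenoate, so the C12–C13 bond and the 13Z enoate arise together.

Step 15
Reactants: 21 methyl (2Z)-5-[(1R,2R,4aS,6R,8aS)-2-[(tert-butyldimethylsilyloxy)methyl]-5,5,8a-trimethyl-6-(triethylsilyloxy)decahydronaphthalen-1-yl]-3-methylpent-2-enoate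
Product: 22 methyl (2Z)-5-[(1R,2R,4aS,6R,8aS)-6-hydroxy-2-(hydroxymethyl)-5,5,8a-trimethyldecahydronaphthalen-1-yl]-3-methylpent-2-enoate
Conditions: HF·pyridine, pyridine, THF, 0 °C → rt
Reagents that add atoms: none
Why: Fluoride-mediated desilylation under buffered acidic conditions removes both silyl ethers without saponifying the methyl ester or isomerising the enoate.

Step 16
Reactants: 22 methyl (2Z)-5-[(1R,2R,4aS,6R,8aS)-6-hydroxy-2-(hydroxymethyl)-5,5,8a-trimethyldecahydronaphthalen-1-yl]-3-methylpent-2-enoate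
Product: 23 methyl (2Z)-5-[(1R,2R,4aS,6R,8aS)-2-formyl-6-hydroxy-5,5,8a-trimethyldecahydronaphthalen-1-yl]-3-methylpent-2-enoate (C8 epimer of the target with the formyl group axial)
Conditions: TEMPO (0.1 equiv), PhI(OAc)2 (1.2 equiv), CH2Cl2, rt
Reagents that add atoms: none
Why: Oxoammonium-mediated oxidation (TEMPO with PhI(OAc)2) is selective for primary over hindered secondary alcohols, so C17 should be oxidised to the aldehyde while the neopentyl-type C3 hydroxyl stays, and it stops at the aldehyde in anhydrous solvent.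

Step 17
Reactants: 23 methyl (2Z)-5-[(1R,2R,4aS,6R,8aS)-2-formyl-6-hydroxy-5,5,8a-trimethyldecahydronaphthalen-1-yl]-3-methylpent-2-enoate
Product: 24 methyl (2Z)-5-[(1R,2S,4aS,6R,8aS)-2-formyl-6-hydroxy-5,5,8a-trimethyldecahydronaphthalen-1-yl]-3-methylpent-2-enoate (target, CNP0188570.1)
Conditions: DBU (0.3 equiv), CH2Cl2, rt
Reagents that add atoms: none
Why: Base-mediated epimerisation through the aldehyde enolate: the axial formyl group at C8 is 1,3-diaxial to the C10 methyl group, so equilibration should move it to the equatorial position trans to the C9 side chain and thereby set C8 as in the target, while C9 has no acidifying group and the γ-hydrogens of the enoate are far less acidic.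

**Compound list**

1 | geranyl acetate, (2E)-3,7-dimethylocta-2,6-dien-1-yl acetate | CC(C)=CCC/C(C)=C/COC(C)=O | starting material
2 | 3-[(3E)-5-acetoxy-3-methylpent-3-en-1-yl]-5,5-dimethyl-1,2,4-trioxolane (secondary ozonide, not isolated) | CC1(C)OOC(CC/C(C)=C/COC(C)=O)O1 | intermediate
3 | (2E)-3-methyl-6-oxohex-2-en-1-yl acetate | O=CCC/C(C)=C/COC(C)=O | intermediate
4 | 1-methoxy-2-methyl-1-(trimethylsilyloxy)prop-1-ene | COC(O[Si](C)(C)C)=C(C)C | starting material
5 | methyl (3R,6E)-8-acetoxy-2,2,6-trimethyl-3-(trimethylsilyloxy)oct-6-enoate (not isolated) | CC(=O)OC/C=C(\C)CC[C@@H](O[Si](C)(C)C)C(C)(C)C(=O)OC | intermediate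
6 | methyl (3R,6E)-8-acetoxy-3-hydroxy-2,2,6-trimethyloct-6-enoate | CC(=O)OC/C=C(\C)CC[C@@H](O)C(C)(C)C(=O)OC | intermediate
7 | methyl (3R,6E)-3,8-dihydroxy-2,2,6-trimethyloct-6-enoate | OC/C=C(\C)CC[C@@H](O)C(C)(C)C(=O)OC | intermediate
8 | methyl (3R,6E)-2,2,6-trimethyl-3,8-bis(triethylsilyloxy)oct-6-enoate | CC[Si](CC)(CC)OC/C=C(\C)CC[C@@H](O[Si](CC)(CC)CC)C(C)(C)C(=O)OC | intermediate
9 | (3R,6E)-2,2,6-trimethyl-3,8-bis(triethylsilyloxy)oct-6-en-1-ol | CC[Si](CC)(CC)OC/C=C(\C)CC[C@@H](O[Si](CC)(CC)CC)C(C)(C)CO | intermediate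
10 | (3R,6E)-2,2,6-trimethyl-3,8-bis(triethylsilyloxy)oct-6-enal | CC[Si](CC)(CC)OC/C=C(\C)CC[C@@H](O[Si](CC)(CC)CC)C(C)(C)C=O | intermediate
11 | (1E,4R,7E)-1-iodo-3,3,7-trimethyl-4,9-bis(triethylsilyloxy)nona-1,7-diene | CC[Si](CC)(CC)OC/C=C(\C)CC[C@@H](O[Si](CC)(CC)CC)C(C)(C)/C=C/I | intermediate
12 | (E)-3-(tert-butyldimethylsilyloxy)prop-1-enylboronic acid pinacol ester | CC(C)(C)[Si](C)(C)OC/C=C/B1OC(C)(C)C(C)(C)O1 | starting material
13 | (2E,6R,8E,10E)-12-(tert-butyldimethylsilyloxy)-3,7,7-trimethyl-1,6-bis(triethylsilyloxy)dodeca-2,8,10-triene | CC[Si](CC)(CC)OC/C=C(\C)CC[C@@H](O[Si](CC)(CC)CC)C(C)(C)/C=C/C=C/CO[Si](C)(C)C(C)(C)C | intermediate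
14 | (2E,6R,8E,10E)-12-(tert-butyldimethylsilyloxy)-3,7,7-trimethyl-6-(triethylsilyloxy)dodeca-2,8,10-trien-1-ol | OC/C=C(\C)CC[C@@H](O[Si](CC)(CC)CC)C(C)(C)/C=C/C=C/CO[Si](C)(C)C(C)(C)C | intermediate
15 | (2E,6R,8E,10E)-12-(tert-butyldimethylsilyloxy)-3,7,7-trimethyl-6-(triethylsilyloxy)dodeca-2,8,10-trienal | O=C/C=C(\C)CC[C@@H](O[Si](CC)(CC)CC)C(C)(C)/C=C/C=C/CO[Si](C)(C)C(C)(C)C | intermediate
16 | (1R,2R,4aS,6R,8aR)-2-[(tert-butyldimethylsilyloxy)methyl]-5,5,8a-trimethyl-6-(triethylsilyloxy)-1,2,4a,5,6,7,8,8a-octahydronaphthalene-1-carbaldehyde | O=C[C@@H]1[C@H](CO[Si](C)(C)C(C)(C)C)C=C[C@@H]2C(C)(C)[C@H](O[Si](CC)(CC)CC)CC[C@@]12C | intermediate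
17 | (1R,2R,4aS,6R,8aR)-2-[(tert-butyldimethylsilyloxy)methyl]-5,5,8a-trimethyl-6-(triethylsilyloxy)decahydronaphthalene-1-carbaldehyde | O=C[C@@H]1[C@H](CO[Si](C)(C)C(C)(C)C)CC[C@@H]2C(C)(C)[C@H](O[Si](CC)(CC)CC)CC[C@@]12C | intermediate
18 | tert-butyl{[(1R,2R,4aS,6R,8aS)-1-ethenyl-5,5,8a-trimethyl-6-(triethylsilyloxy)decahydronaphthalen-2-yl]methoxy}dimethylsilane | C=C[C@@H]1[C@H](CO[Si](C)(C)C(C)(C)C)CC[C@@H]2C(C)(C)[C@H](O[Si](CC)(CC)CC)CC[C@@]12C | intermediate
19 | methyl (2Z)-3-iodobut-2-enoate | COC(=O)/C=C(/C)I | starting material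
20 | 9-{2-[(1R,2R,4aS,6R,8aS)-2-[(tert-butyldimethylsilyloxy)methyl]-5,5,8a-trimethyl-6-(triethylsilyloxy)decahydronaphthalen-1-yl]ethyl}-9-borabicyclo[3.3.1]nonane (not isolated) | B1(CC[C@@H]2[C@H](CO[Si](C)(C)C(C)(C)C)CC[C@@H]3C(C)(C)[C@H](O[Si](CC)(CC)CC)CC[C@@]23C)C2CCCC1CCC2 | intermediate
21 | methyl (2Z)-5-[(1R,2R,4aS,6R,8aS)-2-[(tert-butyldimethylsilyloxy)methyl]-5,5,8a-trimethyl-6-(triethylsilyloxy)decahydronaphthalen-1-yl]-3-methylpent-2-enoate | COC(=O)/C=C(/C)CC[C@@H]1[C@H](CO[Si](C)(C)C(C)(C)C)CC[C@@H]2C(C)(C)[C@H](O[Si](CC)(CC)CC)CC[C@@]12C | intermediate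
22 | methyl (2Z)-5-[(1R,2R,4aS,6R,8aS)-6-hydroxy-2-(hydroxymethyl)-5,5,8a-trimethyldecahydronaphthalen-1-yl]-3-methylpent-2-enoate | COC(=O)/C=C(/C)CC[C@@H]1[C@H](CO)CC[C@@H]2C(C)(C)[C@H](O)CC[C@@]12C | intermediate
23 | methyl (2Z)-5-[(1R,2R,4aS,6R,8aS)-2-formyl-6-hydroxy-5,5,8a-trimethyldecahydronaphthalen-1-yl]-3-methylpent-2-enoate | COC(=O)/C=C(/C)CC[C@@H]1[C@H](C=O)CC[C@@H]2C(C)(C)[C@H](O)CC[C@@]12C | intermediate
24 | methyl (2Z)-5-[(1R,2S,4aS,6R,8aS)-2-formyl-6-hydroxy-5,5,8a-trimethyldecahydronaphthalen-1-yl]-3-methylpent-2-enoate | COC(=O)/C=C(/C)CC[C@@H]1[C@@H](C=O)CC[C@@H]2C(C)(C)[C@H](O)CC[C@@]12C | target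

**Step count and risks**

Total step count: 17. Longest linear sequence: 17 steps (1 → 24); compounds 4, 12 and 19 are bought and enter directly.

Steps most likely to fail:

Step 11. The cycloaddition may stall, because the C5–C10 bond joins a carbon that becomes quaternary to a carbon flanked by the gem-dimethyl centre. At the temperature then needed, the Lewis acid may ionise the dienylic silyl ether or scramble the enal geometry, and the diene-face control by C3 may be incomplete. The fallback sets out from 15 and comes back at 16. It changes the activating group from a Lewis-acid-bound aldehyde to a cationic acetal. Aprotic acetalisation of 15 (1,2-bis(trimethylsilyloxy)ethane, catalytic Me3SiOTf, CH2Cl2, −78 °C) should give 2-[(1E,5R,7E,9E)-11-(tert-butyldimethylsilyloxy)-2,6,6-trimethyl-5-(triethylsilyloxy)undeca-1,7,9-trien-1-yl]-1,3-dioxolane F1. Ionisation of the acetal by the same silyl triflate or by catalytic TfOH opens it to a vinyl oxocarbenium ion, a far stronger dienophile than the aluminium-bound enal. The ionic Diels–Alder reaction should then form the same two bonds at −78 °C with the same endo topology and give 2-[(1R,2R,4aS,6R,8aR)-2-[(tert-butyldimethylsilyloxy)methyl]-5,5,8a-trimethyl-6-(triethylsilyloxy)-1,2,4a,5,6,7,8,8a-octahydronaphthalen-1-yl]-1,3-dioxolane F2. Mild hydrolysis (PPTS, wet acetone) returns aldehyde 16.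

Step 2. Face discrimination at the unbranched aldehyde may be incomplete, and the B–H promoter may reduce part of the aldehyde, so that 6 is obtained with too low an enantiomeric purity. The fallback sets out from such 6 and comes back at 6. It replaces asymmetric C–C bond formation by asymmetric ketone reduction. Dess–Martin oxidation gives methyl (6E)-8-acetoxy-2,2,6-trimethyl-3-oxooct-6-enoate F3. Its ketone lies between a quaternary carbon and a methylene group, so Corey–Bakshi–Shibata reduction ((S)-2-methyl-CBS-oxazaborolidine, catecholborane, toluene, −78 °C), with the ester-bearing quaternary carbon as the large group, should return the (3R)-alcohol 6.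

Step 14. Hydroboration of the congested vinyl group by the bulky 9-BBN dimer may be incomplete, and the Z geometry may erode through addition–elimination at the β-iodoenoate under the basic aqueous coupling conditions. The fallback sets out from 18 and comes back at 21. It replaces the borane coupling by a base-free organozinc coupling. Hydroboration with the smaller dicyclohexylborane and oxidative work-up (NaOH, H2O2) gives 2-[(1R,2R,4aS,6R,8aS)-2-[(tert-butyldimethylsilyloxy)methyl]-5,5,8a-trimethyl-6-(triethylsilyloxy)decahydronaphthalen-1-yl]ethan-1-ol F4. Appel iodination (I2, PPh3, imidazole) gives tert-butyl{[(1R,2R,4aS,6R,8aS)-1-(2-iodoethyl)-5,5,8a-trimethyl-6-(triethylsilyloxy)decahydronaphthalen-2-yl]methoxy}dimethylsilane F5. Zinc insertion (Zn dust, LiCl, THF) gives {2-[(1R,2R,4aS,6R,8aS)-2-[(tert-butyldimethylsilyloxy)methyl]-5,5,8a-trimethyl-6-(triethylsilyloxy)decahydronaphthalen-1-yl]ethyl}zinc iodide F6. Negishi coupling of this reagent with 19 (Pd(PPh3)4, THF, rt) should give 21 with retention of the Z geometry.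

**Further compounds**

F1 | step 11 | 2-[(1E,5R,7E,9E)-11-(tert-butyldimethylsilyloxy)-2,6,6-trimethyl-5-(triethylsilyloxy)undeca-1,7,9-trien-1-yl]-1,3-dioxolane | C1COC(O1)/C=C(\C)CC[C@@H](O[Si](CC)(CC)CC)C(C)(C)/C=C/C=C/CO[Si](C)(C)C(C)(C)C
F2 | step 11 | 2-[(1R,2R,4aS,6R,8aR)-2-[(tert-butyldimethylsilyloxy)methyl]-5,5,8a-trimethyl-6-(triethylsilyloxy)-1,2,4a,5,6,7,8,8a-octahydronaphthalen-1-yl]-1,3-dioxolane | C1COC(O1)[C@@H]2[C@H](CO[Si](C)(C)C(C)(C)C)C=C[C@@H]3C(C)(C)[C@H](O[Si](CC)(CC)CC)CC[C@@]23C
F3 | step 2 | methyl (6E)-8-acetoxy-2,2,6-trimethyl-3-oxooct-6-enoate | CC(=O)OC/C=C(\C)CCC(=O)C(C)(C)C(=O)OC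
F4 | step 14 | 2-[(1R,2R,4aS,6R,8aS)-2-[(tert-butyldimethylsilyloxy)methyl]-5,5,8a-trimethyl-6-(triethylsilyloxy)decahydronaphthalen-1-yl]ethan-1-ol | OCC[C@@H]1[C@H](CO[Si](C)(C)C(C)(C)C)CC[C@@H]2C(C)(C)[C@H](O[Si](CC)(CC)CC)CC[C@@]12C
F5 | step 14 | tert-butyl{[(1R,2R,4aS,6R,8aS)-1-(2-iodoethyl)-5,5,8a-trimethyl-6-(triethylsilyloxy)decahydronaphthalen-2-yl]methoxy}dimethylsilane | ICC[C@@H]1[C@H](CO[Si](C)(C)C(C)(C)C)CC[C@@H]2C(C)(C)[C@H](O[Si](CC)(CC)CC)CC[C@@]12C
F6 | step 14 | {2-[(1R,2R,4aS,6R,8aS)-2-[(tert-butyldimethylsilyloxy)methyl]-5,5,8a-trimethyl-6-(triethylsilyloxy)decahydronaphthalen-1-yl]ethyl}zinc iodide | I[Zn]CC[C@@H]1[C@H](CO[Si](C)(C)C(C)(C)C)CC[C@@H]2C(C)(C)[C@H](O[Si](CC)(CC)CC)CC[C@@]12C
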